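# Proposed total synthesis of borregomycin E by chromium carbene benzannulation

## Analysis of the target

Borregomycin E (23) is 2,9-dichloro-5,6-dimethoxy-11,12-dihydroindolo[2,3-a]carbazole, five fused aromatic rings in which two 6-chloroindole units are joined C2 to C2 (C11a–C11b) and bridged C3 to C3 by the two methoxy-bearing carbons C5 and C6. The molecule is planar and achiral, has no stereocentre, and a mirror plane bisects the C5–C6 and C11a–C11b bonds. Its sensitive features are two aryl chlorides that must outlive organolithium and palladium chemistry, an electron-rich dimethoxyarene that oxidises readily towards the ortho-quinone level, and two neighbouring N–H groups that a one-carbon electrophile can bridge. The difficulty lies in the central benzene ring C4b–C5–C6–C6a–C11a–C11b, which is hexasubstituted and carries O, O, C, N, N and C in sequence. The strategy rests on one feature of that ring: C5–OMe sits on C4b (indole C3 of the left-hand indole), and para to it C11a sits on C11b (indole C2) and bears a heteroatom. This 1,4-pattern, with C6 and C6a in between, is what a carbene-complex benzannulation produces from an indol-3-yl methoxycarbene (C5), an alkyne (C6, C6a) and one carbonyl ligand (C11a). The heteroatom needed at C11a is nitrogen, so the oxygen that the benzannulation places there has to serve as a leaving group afterwards.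

## Retrosynthetic reasoning

**23 ⇒ 22 (protecting groups).** The last operation frees both nitrogens: the SEM group on N12 and the tert-butoxycarbonyl group on N11 of 22 are removed together. Keeping both nitrogens masked until the end protects the electron-rich bis-indole from oxidation and from bridging of the N–H pair, and costs a single step.

**22 ⇒ 19 + 20 (N11–C10a and N11–C11a).** N11 is the one ring atom the benzannulation cannot supply, so both of its ring bonds are cut, leading to the bromo triflate 19 and tert-butyl carbamate (20). C10a can carry bromine from the start, and C11a carries the benzannulation oxygen, now a triflate. The forward reaction is a tandem palladium-catalysed N-arylation. It must close a five-membered ring at a hindered triflate and must engage C–Br and C–OTf but neither C–Cl bond.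

**19 ⇒ 18 ⇒ 17 ⇒ 16 (functional-group changes at C6 and C11a).** The C6 methoxy group of 19 is traced to the phenol 18, and that to the aryl boronate 17. The triflate is traced to the phenol 16. Triflating first means the C6 and C11a oxygens are never free phenols at the same time, so they need no differentiation. The C6 oxygen is carried as boron because an alkynyl ether, the obvious source of C6–OMe, is polarised so that its oxygen-bearing carbon becomes the new carbene carbon on insertion. That would place the alkyne oxygen beside the carbonyl-derived carbon, the wrong way round. A boronate has the opposite polar preference and is converted to C–O with retention of position.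

**16 ⇒ 7 + 14 (C5–C6, C6a–C11a and C11a–C11b; the key disconnection).** The central ring is opened into the indol-3-yl methoxycarbene complex 7, the alkynylboronate 14 and one carbonyl ligand of 7. This cut leaves the first indole intact and uses only its C2–H. It delivers C5–OMe from the carbene, the oxygen at C11a from a carbonyl ligand, the chloroaryl ring on C6a and a masked oxygen on C6. Three skeletal bonds and one ring form in a single operation. The forward reaction must insert the alkyne with the aryl end towards the carbonyl-derived carbon, and must insert CO before ring closure.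

**7 ⇒ 3 + 4; 3 ⇒ 2 ⇒ 1.** The carbene carbon is a carbonyl ligand of hexacarbonylchromium (4) attacked by the 3-lithio derivative of bromide 3 and then O-methylated. Bromide 3 comes from the N-protected indole 2 by C3 bromination, and 2 from 6-chloroindole (1). The chlorine of 1 ends at C2 of 23.

**14 ⇒ 11 ⇒ 10 ⇒ 8 + 9.** The C–B bond of 14 is made from the terminal alkyne 11. Alkyne 11 comes from the silylalkyne 10, and 10 from 2-bromo-4-chloro-1-iodobenzene (8) and ethynyltrimethylsilane (9) by coupling at the iodide only. In 8 the bromine is ortho to the alkyne (future C10a) and the chlorine para (future C9).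

## Alternatives that were turned down

**Alternative 1:** The two aryl-to-core bonds C4a–C4b and C6a–C6b are cut in 2,9-dichloro-11,12-dihydroindolo[2,3-a]carbazole-5,6-dione A1, leading to 4,5-bis(2-bromo-5-chloroanilino)cyclohexa-3,5-diene-1,2-dione A2.
- Forward key step: Pd(OAc)2 and KOAc in N,N-dimethylacetamide insert into both C–Br bonds of A2 and arylate the two quinone C–H carbons, closing both pyrrole rings. A1 then needs reduction and double O-methylation to reach 23.
- For: it is the shortest route, it uses the symmetry of the target, the central ring is bought rather than built, and no stoichiometric metal is needed. On step count and convergence it is clearly stronger than the chosen route.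
- Against: an ortho-quinone is an oxidant for zerovalent palladium and an electrophile towards acetate at the temperatures such arylations need. A2 is a vinylogous amide that can tautomerise to a hydroxyquinone imine and must be made from a weakly nucleophilic, ortho-hindered aniline. The end game passes through an air-sensitive catechol that must be O-methylated beside two free N–H groups.
- In its place the chosen route keeps C5 and C6 at the ether oxidation level throughout, keeps the nitrogens masked or absent until the last step, and uses only steps of established type.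

**Alternative 2:** C4b–C11b, C5–C6 and C6a–C11a are cut in 7-chloro-2-(4-chloro-2-nitrophenyl)-3,4-dimethoxy-9-(4-methylbenzenesulfonyl)-9H-carbazole A3, leading to the diyne N-[5-chloro-2-(methoxyethynyl)phenyl]-N-ethynyl-4-methylbenzenesulfonamide A4 and the alkyne 4-chloro-1-(methoxyethynyl)-2-nitrobenzene A5.
- Forward key step: RhCl(PPh3)3 joins A4 and A5 in a (2+2+2) cycloaddition that closes one pyrrole ring and the central ring. A Cadogan-type nitrene closure onto the C–H carbon that becomes C11a, and desulfonylation, would follow.
- For: the metal is catalytic, two rings form at once, and C11a needs no leaving group. On these points it is stronger than the chosen route.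
- Against: insertion of A5 into the rhodacycle from A4 must join the two methoxy-bearing carbons head to head, which neither steric nor polar effects clearly enforce. Three hydrolytically fragile alkynes (a terminal ynamide and two alkynyl ethers) lengthen the preparation and can oligomerise. The later nitrene has a methoxy-bearing ortho carbon as a competing site.
- Both routes build the central ring from an alkyne and both face a regiochemical question. In the chosen route it is answered by the fixed roles of carbene carbon and carbonyl ligand and by the polarity of a boronate, at the price of stoichiometric chromium and an oxygen-to-nitrogen exchange at C11a.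

**Alternative 3:** N11–C11a and C6–C6a are cut in tert-butyl 2,9-dichloro-5,6-dimethoxy-11H-indolo[2,3-a]carbazole-12-carboxylate A6, leading to tert-butyl 2-[(2-azido-4-chlorophenyl)ethynyl]-6-chloro-3-(1,2-dimethoxyethenyl)-1H-indole-1-carboxylate A7.
- Forward key step: under Ph3PAuNTf2 the azide nitrogen adds to the gold-activated alkyne at C11a with loss of dinitrogen, and the α-imino gold carbene at C6a is captured by the enol ether carbon C6. This closes the second pyrrole and the central ring.
- For: N11 is introduced without palladium or a leaving group, two rings close catalytically, and A6 is one deprotection from 23. Its end game is more economical than that of the chosen route.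
- Against: A7 requires a long linear build of a 2,3-difunctionalised 6-chloroindole carrying a 1,2-dimethoxyvinyl unit, for which no simple reagent exists, and an aryl azide. The enol ether is labile to cationic gold and adventitious acid. It can also attack the activated alkyne at C6a before the azide does, which leads away from A6.
- The chosen route offers instead a convergent union of two three-step fragments, commodity reagents for every heteroatom, and a ring synthesis whose regiochemistry can be argued from polarity.

Key step: step 7

Remark on the chemistry: the C6 oxygen is carried through the benzannulation as a pinacol boronate instead of a methoxy group on the alkyne, because an alkynyl ether is expected to insert with the opposite orientation. The three ring bonds formed are unchanged.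

Abbreviations: SEM = [2-(trimethylsilyl)ethoxy]methyl; Bpin = 4,4,5,5-tetramethyl-1,3,2-dioxaborolan-2-yl. Locants such as C5, C6a, C11a and N11 refer to the indolo[2,3-a]carbazole skeleton of 23. Carbazole intermediates are named with carbazole locants (C1 = future C11a, C2 = C6a, C3 = C6, C4 = C5).

## Route

Step 1
Reactants: 1 6-chloroindole
Product: 2 6-chloro-1-SEM-1H-indole
Conditions: NaH, DMF, 0 °C; SEMCl, 0 °C → rt
Reagents that add atoms: [2-(trimethylsilyl)ethoxy]methyl chloride (SEMCl), C[Si](C)(C)CCOCCl
Why: N-Deprotonation and SN2 alkylation by the chloromethyl ether. The N–CH2 group is small enough to leave C2 open for the later ring closure and is stable to organolithium, zerovalent chromium and palladium chemistry.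

Step 2
Reactants: 2 6-chloro-1-SEM-1H-indole
Product: 3 3-bromo-6-chloro-1-SEM-1H-indole
Conditions: NBS (1.0 equiv), THF, 0 °C, dark
Reagents that add atoms: N-bromosuccinimide, O=C1CCC(=O)N1Br
Why: Electrophilic aromatic bromination at C3, the most nucleophilic position of an N-alkylindole. One equivalent at low temperature should avoid 2,3-dibromination, and the bromide is used without storage.

Step 3
Reactants: 3 3-bromo-6-chloro-1-SEM-1H-indole, 4 hexacarbonylchromium Cr(CO)6
Product: 7 pentacarbonyl[(6-chloro-1-SEM-1H-indol-3-yl)(methoxy)methylidene]chromium, via 3-lithioindole 5 (not isolated), via lithium acylpentacarbonylchromate 6 (not isolated)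
Conditions: t-BuLi (2 equiv), THF, −78 °C; Cr(CO)6, −78 °C → rt; then MeOTf, CH2Cl2, 0 °C
Reagents that add atoms: methyl trifluoromethanesulfonate, COS(=O)(=O)C(F)(F)F
Why: Fischer carbene synthesis. Bromine–lithium exchange at −78 °C is faster than attack on C–Cl or migration of lithium to C2, the aryllithium adds to a carbonyl ligand, and the acylchromate oxygen is methylated by the hard triflate.

Step 4
Reactants: 8 2-bromo-4-chloro-1-iodobenzene, 9 ethynyltrimethylsilane
Product: 10 [(2-bromo-4-chlorophenyl)ethynyl]trimethylsilane
Conditions: PdCl2(PPh3)2 (cat.), CuI (cat.), Et3N, THF, rt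
Reagents that add atoms: none
Why: Sonogashira coupling. At room temperature zerovalent palladium inserts into C–I far faster than into C–Br or C–Cl, so only the iodide is replaced.

Step 5
Reactants: 10 [(2-bromo-4-chlorophenyl)ethynyl]trimethylsilane
Product: 11 2-bromo-4-chloro-1-ethynylbenzene
Conditions: K2CO3 (cat.), MeOH, rt
Reagents that add atoms: none
Why: Methoxide-induced protodesilylation of an alkynylsilane. The aryl halides are inert to these conditions.

Step 6
Reactants: 11 2-bromo-4-chloro-1-ethynylbenzene
Product: 14 2-[(2-bromo-4-chlorophenyl)ethynyl]-4,4,5,5-tetramethyl-1,3,2-dioxaborolane, via alkynylmagnesium bromide 12 (not isolated), via bromomagnesium alkynylborate 13 (not isolated)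
Conditions: EtMgBr, THF, 0 → 40 °C; i-PrOBpin, −78 °C → rt; HCl (Et2O), −78 °C → rt; non-aqueous work-up
Reagents that add atoms: 2-isopropoxy-4,4,5,5-tetramethyl-1,3,2-dioxaborolane, CC(C)OB1OC(C)(C)C(C)(C)O1
Why: The Grignard reagent deprotonates the alkyne without bromine–magnesium exchange at the aryl bromide. The acetylide adds to boron, and anhydrous acid collapses the borate to the alkynylboronic ester (standard alkynylboronate synthesis). The product is hydrolytically labile and is handled dry.

Step 7
Reactants: 7 pentacarbonyl[(6-chloro-1-SEM-1H-indol-3-yl)(methoxy)methylidene]chromium, 14 2-[(2-bromo-4-chlorophenyl)ethynyl]-4,4,5,5-tetramethyl-1,3,2-dioxaborolane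
Product: 16 2-(2-bromo-4-chlorophenyl)-7-chloro-4-methoxy-3-Bpin-9-SEM-9H-carbazol-1-ol, via tricarbonylchromium arene complex 15 (not isolated)
Conditions: 14 (2 equiv), THF, 60 °C; then air, rt
Reagents that add atoms: none
Why: Heating expels one carbonyl ligand from the zerovalent chromium carbene complex, the alkyne coordinates and inserts into the Cr=C bond to give an η1,η3-vinylcarbene, a carbonyl ligand then inserts to give a chromium-bound dienylketene whose second double bond is the indole C2–C3 bond, and 6π-electrocyclisation onto indole C2 followed by tautomerisation gives the phenol as its Cr(CO)3 complex 15, from which air removes the metal. The closest known reaction type is the Dötz benzannulation of aryl(alkoxy)carbene chromium complexes with alkynylboronic esters, together with the same benzannulation of indolyl carbene complexes to hydroxycarbazoles. The one ring formed, the central benzene ring, is closed by the 6π-electrocyclic step (C11a–C11b), after C5–C6 and C6a–C11a have been made in the alkyne and carbonyl insertions; no stereocentre arises. The step needs one regiochemistry, with the aryl-bearing alkyne carbon next to the carbonyl-derived carbon and the boron-bearing carbon on the carbene carbon: the π-acceptor boron avoids the electron-poor new carbene carbon while the aryl group stabilises it, and the twisted ortho-bromoaryl group is also the more demanding end, so polar and steric preferences point the same way. It also needs carbonyl insertion to win over direct five-ring closure of the donor-rich indolyl carbene, which THF, a moderate temperature and an excess of alkyne favour, and it needs the C–Br, C–Cl and C–B bonds to stay untouched, as they should towards zerovalent chromium.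

Step 8
Reactants: 16 2-(2-bromo-4-chlorophenyl)-7-chloro-4-methoxy-3-Bpin-9-SEM-9H-carbazol-1-ol
Product: 17 2-(2-bromo-4-chlorophenyl)-7-chloro-4-methoxy-3-Bpin-9-SEM-9H-carbazol-1-yl trifluoromethanesulfonate
Conditions: Tf2O, pyridine, CH2Cl2, −20 → 0 °C
Reagents that add atoms: trifluoromethanesulfonic anhydride, O=S(=O)(OS(=O)(=O)C(F)(F)F)C(F)(F)F
Why: O-Sulfonylation of the phenol. It turns the C11a oxygen into a leaving group and at the same time removes the oxidation-prone 4-methoxyphenol, so the crude phenol is triflated without delay.

Step 9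
Reactants: 17 2-(2-bromo-4-chlorophenyl)-7-chloro-4-methoxy-3-Bpin-9-SEM-9H-carbazol-1-yl trifluoromethanesulfonate
Product: 18 2-(2-bromo-4-chlorophenyl)-7-chloro-3-hydroxy-4-methoxy-9-SEM-9H-carbazol-1-yl trifluoromethanesulfonate
Conditions: NaBO3·4H2O, THF/H2O, rt
Reagents that add atoms: sodium perborate (NaBO3·4H2O, peroxoborate dimer), [Na+].[Na+].O[B-]1(O)OO[B-](O)(O)OO1
Why: Peroxide adds to boron and the aryl group migrates to oxygen with retention of position (boronate oxidation). Perborate is mild enough to spare the aryl triflate and the SEM group.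

Step 10
Reactants: 18 2-(2-bromo-4-chlorophenyl)-7-chloro-3-hydroxy-4-methoxy-9-SEM-9H-carbazol-1-yl trifluoromethanesulfonate
Product: 19 2-(2-bromo-4-chlorophenyl)-7-chloro-3,4-dimethoxy-9-SEM-9H-carbazol-1-yl trifluoromethanesulfonate
Conditions: MeI, K2CO3, DMF, rt
Reagents that add atoms: iodomethane, CI
Why: Williamson O-methylation of the only free phenol. Carbonate in DMF at room temperature does not cleave the aryl triflate.

Step 11
Reactants: 19 2-(2-bromo-4-chlorophenyl)-7-chloro-3,4-dimethoxy-9-SEM-9H-carbazol-1-yl trifluoromethanesulfonate, 20 tert-butyl carbamate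
Product: 22 tert-butyl 2,9-dichloro-5,6-dimethoxy-12-SEM-12H-indolo[2,3-a]carbazole-11-carboxylate, via aryl carbamate 21 (not isolated)
Conditions: Pd2(dba)3 (cat.), Xantphos, Cs2CO3, 1,4-dioxane, 100 °C
Reagents that add atoms: none
Why: Tandem Buchwald–Hartwig amidation (double N-arylation of a carbamate by a biaryl bis-electrophile). The carbamate is arylated first at the more accessible C–Br bond, and the aryl carbamate then closes the pyrrole ring at the neighbouring triflate. The Pd/Xantphos catalyst activates bromide and triflate but not the aryl chlorides at this temperature.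

Step 12
Reactants: 22 tert-butyl 2,9-dichloro-5,6-dimethoxy-12-SEM-12H-indolo[2,3-a]carbazole-11-carboxylate
Product: 23 borregomycin E (2,9-dichloro-5,6-dimethoxy-11,12-dihydroindolo[2,3-a]carbazole)
Conditions: Bu4NF, ethylenediamine, DMF, 80 °C
Reagents that add atoms: none
Why: Fluoride attacks silicon and the SEM group fragments to fluorotrimethylsilane, ethene and formaldehyde, which ethylenediamine captures before it can bridge N11 and N12. The N-Boc group on the weakly basic carbazole nitrogen is an activated carbamate and is transferred to the diamine under the same conditions.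

## Compound list

1 | 6-chloroindole | Clc1ccc2cc[nH]c2c1 | starting material
2 | 6-chloro-1-{[2-(trimethylsilyl)ethoxy]methyl}-1H-indole | C[Si](C)(C)CCOCn1ccc2ccc(Cl)cc21 | intermediate
3 | 3-bromo-6-chloro-1-{[2-(trimethylsilyl)ethoxy]methyl}-1H-indole | C[Si](C)(C)CCOCn1cc(Br)c2ccc(Cl)cc21 | intermediate
4 | hexacarbonylchromium Cr(CO)6 | O=C=[Cr](=C=O)(=C=O)(=C=O)(=C=O)=C=O | starting material
5 | (6-chloro-1-{[2-(trimethylsilyl)ethoxy]methyl}-1H-indol-3-yl)lithium | [Li]c1cn(COCC[Si](C)(C)C)c2cc(Cl)ccc12 | intermediate (not isolated)
6 | lithium pentacarbonyl[(6-chloro-1-{[2-(trimethylsilyl)ethoxy]methyl}-1H-indol-3-yl)(oxido)methylidene]chromate | [Li+].[O-]C(=[Cr](=C=O)(=C=O)(=C=O)(=C=O)=C=O)c1cn(COCC[Si](C)(C)C)c2cc(Cl)ccc12 | intermediate (not isolated)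
7 | pentacarbonyl[(6-chloro-1-{[2-(trimethylsilyl)ethoxy]methyl}-1H-indol-3-yl)(methoxy)methylidene]chromium | COC(=[Cr](=C=O)(=C=O)(=C=O)(=C=O)=C=O)c1cn(COCC[Si](C)(C)C)c2cc(Cl)ccc12 | intermediate
8 | 2-bromo-4-chloro-1-iodobenzene | Clc1ccc(I)c(Br)c1 | starting material
9 | ethynyltrimethylsilane | C#C[Si](C)(C)C | starting material
10 | [(2-bromo-4-chlorophenyl)ethynyl]trimethylsilane | C[Si](C)(C)C#Cc1ccc(Cl)cc1Br | intermediate
11 | 2-bromo-4-chloro-1-ethynylbenzene | C#Cc1ccc(Cl)cc1Br | intermediate
12 | [(2-bromo-4-chlorophenyl)ethynyl]magnesium bromide | Br[Mg]C#Cc1ccc(Cl)cc1Br | intermediate (not isolated)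
13 | bromomagnesium 2-[(2-bromo-4-chlorophenyl)ethynyl]-2-isopropoxy-4,4,5,5-tetramethyl-1,3,2-dioxaborolan-2-uide | CC(C)O[B-]1(C#Cc2ccc(Cl)cc2Br)OC(C)(C)C(C)(C)O1.[Mg+]Br | intermediate (not isolated)
14 | 2-[(2-bromo-4-chlorophenyl)ethynyl]-4,4,5,5-tetramethyl-1,3,2-dioxaborolane | CC1(C)OB(C#Cc2ccc(Cl)cc2Br)OC1(C)C | intermediate
15 | tricarbonyl(η6-arene)chromium complex of 16, Cr(CO)3 on the newly formed benzene ring (hapto bond written as a dot) | COc1c(B2OC(C)(C)C(C)(C)O2)c(-c2ccc(Cl)cc2Br)c(O)c2c1c1ccc(Cl)cc1n2COCC[Si](C)(C)C.O=C=[Cr](=C=O)=C=O | intermediate (not isolated)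
16 | 2-(2-bromo-4-chlorophenyl)-7-chloro-4-methoxy-3-(4,4,5,5-tetramethyl-1,3,2-dioxaborolan-2-yl)-9-{[2-(trimethylsilyl)ethoxy]methyl}-9H-carbazol-1-ol | COc1c(B2OC(C)(C)C(C)(C)O2)c(-c2ccc(Cl)cc2Br)c(O)c2c1c1ccc(Cl)cc1n2COCC[Si](C)(C)C | intermediate
17 | 2-(2-bromo-4-chlorophenyl)-7-chloro-4-methoxy-3-(4,4,5,5-tetramethyl-1,3,2-dioxaborolan-2-yl)-9-{[2-(trimethylsilyl)ethoxy]methyl}-9H-carbazol-1-yl trifluoromethanesulfonate | COc1c(B2OC(C)(C)C(C)(C)O2)c(-c2ccc(Cl)cc2Br)c(OS(=O)(=O)C(F)(F)F)c2c1c1ccc(Cl)cc1n2COCC[Si](C)(C)C | intermediate
18 | 2-(2-bromo-4-chlorophenyl)-7-chloro-3-hydroxy-4-methoxy-9-{[2-(trimethylsilyl)ethoxy]methyl}-9H-carbazol-1-yl trifluoromethanesulfonate | COc1c(O)c(-c2ccc(Cl)cc2Br)c(OS(=O)(=O)C(F)(F)F)c2c1c1ccc(Cl)cc1n2COCC[Si](C)(C)C | intermediate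
19 | 2-(2-bromo-4-chlorophenyl)-7-chloro-3,4-dimethoxy-9-{[2-(trimethylsilyl)ethoxy]methyl}-9H-carbazol-1-yl trifluoromethanesulfonate | COc1c(OC)c(-c2ccc(Cl)cc2Br)c(OS(=O)(=O)C(F)(F)F)c2c1c1ccc(Cl)cc1n2COCC[Si](C)(C)C | intermediate
20 | tert-butyl carbamate | CC(C)(C)OC(N)=O | starting material
21 | tert-butyl N-{5-chloro-2-[7-chloro-3,4-dimethoxy-1-(trifluoromethanesulfonyloxy)-9-{[2-(trimethylsilyl)ethoxy]methyl}-9H-carbazol-2-yl]phenyl}carbamate | COc1c(OC)c(-c2ccc(Cl)cc2NC(=O)OC(C)(C)C)c(OS(=O)(=O)C(F)(F)F)c2c1c1ccc(Cl)cc1n2COCC[Si](C)(C)C | intermediate (not isolated)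
22 | tert-butyl 2,9-dichloro-5,6-dimethoxy-12-{[2-(trimethylsilyl)ethoxy]methyl}-12H-indolo[2,3-a]carbazole-11-carboxylate | COc1c(OC)c2c3ccc(Cl)cc3n(C(=O)OC(C)(C)C)c2c2c1c1ccc(Cl)cc1n2COCC[Si](C)(C)C | intermediate
23 | borregomycin E, 2,9-dichloro-5,6-dimethoxy-11,12-dihydroindolo[2,3-a]carbazole | COc1c(OC)c2c3ccc(Cl)cc3[nH]c2c2[nH]c3cc(Cl)ccc3c12 | target

## Step count and least certain steps

Total: 12 steps. Longest linear sequence: 9 steps (steps 1–3 and 7–12 from 6-chloroindole). The alkyne branch (steps 4–6) joins at step 7 and is equally long.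

**Step 7 (key step).** Three processes are most likely to interfere.
- Ring closure before carbonyl insertion. The indol-3-yl carbene is strongly donor-stabilised, and such complexes tend to give five-membered-ring or simple insertion products.
- Erosion of regiocontrol, if the bulk of the boronate outweighs its polar preference.
- Protodeboronation or over-oxidation of the electron-rich 4-methoxyphenol during removal of chromium.

The fallback sets out from 7 and 11 and returns at 19; it places the C6 oxygen after the ring synthesis. Benzannulation of 7 with the terminal alkyne 11 (THF, 60 °C, then air) should give 2-(2-bromo-4-chlorophenyl)-7-chloro-4-methoxy-9-SEM-9H-carbazol-1-ol F1. Terminal arylalkynes are the best-behaved partners and reliably place the substituent next to the hydroxyl group. Oxidative dearomatisation with PhI(OAc)2 in MeOH at 0 °C gives the quinone monoketal 2-(2-bromo-4-chlorophenyl)-7-chloro-4,4-dimethoxy-9-SEM-4,9-dihydro-1H-carbazol-1-one F2. Acid-catalysed conjugate addition of methanol to its enone β-carbon (camphorsulfonic acid, MeOH, rt), loss of methanol from the ketal carbon and tautomerisation give 2-(2-bromo-4-chlorophenyl)-7-chloro-3,4-dimethoxy-9-SEM-9H-carbazol-1-ol F3. Triflation as in step 8 gives 19.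

**Step 11.** Oxidative addition at the doubly flanked triflate may be slow, so that carbonate cleaves the S–O bond or the catalyst begins to insert into C–Cl bonds. Reductive elimination to an N-Boc nitrogen placed beside the N-SEM nitrogen is also sterically strained, which favours hydrodehalogenation. The fallback sets out from 19 and returns at 23; it forms the two C–N bonds separately and never places a second substituent on nitrogen. Coupling of the bromide with benzophenone imine (Pd2(dba)3, BINAP, Cs2CO3, toluene, 80 °C) gives 2-{4-chloro-2-[(diphenylmethylidene)amino]phenyl}-7-chloro-3,4-dimethoxy-9-SEM-9H-carbazol-1-yl trifluoromethanesulfonate F4. Transimination (NH2OH·HCl, NaOAc, MeOH, rt) gives the aniline 2-(2-amino-4-chlorophenyl)-7-chloro-3,4-dimethoxy-9-SEM-9H-carbazol-1-yl trifluoromethanesulfonate F5. Intramolecular amination of the triflate by the free aniline (Pd2(dba)3, Xantphos, K3PO4, toluene, 100 °C) gives 2,9-dichloro-5,6-dimethoxy-12-SEM-11,12-dihydroindolo[2,3-a]carbazole F6, which gives 23 under the conditions of step 12.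

**Step 3.** The 3-lithioindole may isomerise to the more stable 2-lithio species, since the SEM group directs metalation to C2, while it waits for the poorly soluble Cr(CO)6. O-Methylation of the strongly stabilised acylchromate may also be incomplete. The fallback sets out from 2 and returns at 7; it uses no indolyllithium.
- Vilsmeier formylation (POCl3, DMF) gives 6-chloro-1-SEM-1H-indole-3-carbaldehyde F7.
- Pinnick oxidation (NaClO2, NaH2PO4, 2-methylbut-2-ene) gives 6-chloro-1-SEM-1H-indole-3-carboxylic acid F8.
- Oxalyl chloride with catalytic DMF gives 6-chloro-1-SEM-1H-indole-3-carbonyl chloride F9.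
- Acylation of K2Cr(CO)5 (from Cr(CO)6 and potassium graphite KC8, THF, −78 °C) gives potassium pentacarbonyl[(6-chloro-1-SEM-1H-indol-3-yl)(oxido)methylidene]chromate F10, which is methylated with MeOTf to 7.

**Step 12.** Cleavage of the N–SEM bond of an indole-type nitrogen can be sluggish, and liberated formaldehyde can add to the two neighbouring N–H groups if the scavenger is outpaced. The fallback sets out from 22 and returns at 23; it separates cleavage of the silylethyl ether from loss of the one-carbon unit. BF3·OEt2 in CH2Cl2 (0 °C → rt, aqueous work-up) removes the Boc group and cuts the SEM ether to (2,9-dichloro-5,6-dimethoxy-11H-indolo[2,3-a]carbazol-12-yl)methanol F11. Aqueous NH3 in MeOH/THF at room temperature then expels and traps formaldehyde, giving 23.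

## Further compounds

F1 | step 7 | 2-(2-bromo-4-chlorophenyl)-7-chloro-4-methoxy-9-{[2-(trimethylsilyl)ethoxy]methyl}-9H-carbazol-1-ol | COc1cc(-c2ccc(Cl)cc2Br)c(O)c2c1c1ccc(Cl)cc1n2COCC[Si](C)(C)C
F2 | step 7 | 2-(2-bromo-4-chlorophenyl)-7-chloro-4,4-dimethoxy-9-{[2-(trimethylsilyl)ethoxy]methyl}-4,9-dihydro-1H-carbazol-1-one | COC1(OC)C=C(c2ccc(Cl)cc2Br)C(=O)c2c1c1ccc(Cl)cc1n2COCC[Si](C)(C)C
F3 | step 7 | 2-(2-bromo-4-chlorophenyl)-7-chloro-3,4-dimethoxy-9-{[2-(trimethylsilyl)ethoxy]methyl}-9H-carbazol-1-ol | COc1c(OC)c(-c2ccc(Cl)cc2Br)c(O)c2c1c1ccc(Cl)cc1n2COCC[Si](C)(C)C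
F4 | step 11 | 2-{4-chloro-2-[(diphenylmethylidene)amino]phenyl}-7-chloro-3,4-dimethoxy-9-{[2-(trimethylsilyl)ethoxy]methyl}-9H-carbazol-1-yl trifluoromethanesulfonate | COc1c(OC)c(-c2ccc(Cl)cc2N=C(c2ccccc2)c2ccccc2)c(OS(=O)(=O)C(F)(F)F)c2c1c1ccc(Cl)cc1n2COCC[Si](C)(C)C
F5 | step 11 | 2-(2-amino-4-chlorophenyl)-7-chloro-3,4-dimethoxy-9-{[2-(trimethylsilyl)ethoxy]methyl}-9H-carbazol-1-yl trifluoromethanesulfonate | COc1c(OC)c(-c2ccc(Cl)cc2N)c(OS(=O)(=O)C(F)(F)F)c2c1c1ccc(Cl)cc1n2COCC[Si](C)(C)C
F6 | step 11 | 2,9-dichloro-5,6-dimethoxy-12-{[2-(trimethylsilyl)ethoxy]methyl}-11,12-dihydroindolo[2,3-a]carbazole | COc1c(OC)c2c3ccc(Cl)cc3[nH]c2c2c1c1ccc(Cl)cc1n2COCC[Si](C)(C)C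
F7 | step 3 | 6-chloro-1-{[2-(trimethylsilyl)ethoxy]methyl}-1H-indole-3-carbaldehyde | O=Cc1cn(COCC[Si](C)(C)C)c2cc(Cl)ccc12
F8 | step 3 | 6-chloro-1-{[2-(trimethylsilyl)ethoxy]methyl}-1H-indole-3-carboxylic acid | OC(=O)c1cn(COCC[Si](C)(C)C)c2cc(Cl)ccc12
F9 | step 3 | 6-chloro-1-{[2-(trimethylsilyl)ethoxy]methyl}-1H-indole-3-carbonyl chloride | ClC(=O)c1cn(COCC[Si](C)(C)C)c2cc(Cl)ccc12
F10 | step 3 | potassium pentacarbonyl[(6-chloro-1-{[2-(trimethylsilyl)ethoxy]methyl}-1H-indol-3-yl)(oxido)methylidene]chromate | [K+].[O-]C(=[Cr](=C=O)(=C=O)(=C=O)(=C=O)=C=O)c1cn(COCC[Si](C)(C)C)c2cc(Cl)ccc12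
F11 | step 12 | (2,9-dichloro-5,6-dimethoxy-11H-indolo[2,3-a]carbazol-12-yl)methanol | COc1c(OC)c2c3ccc(Cl)cc3[nH]c2c2c1c1ccc(Cl)cc1n2CO
A1 | alternative 1 | 2,9-dichloro-11,12-dihydroindolo[2,3-a]carbazole-5,6-dione | O=C1C(=O)c2c(-c3[nH]c4cc(Cl)ccc4c31)[nH]c1cc(Cl)ccc21
A2 | alternative 1 | 4,5-bis(2-bromo-5-chloroanilino)cyclohexa-3,5-diene-1,2-dione | O=C1C=C(Nc2cc(Cl)ccc2Br)C(Nc2cc(Cl)ccc2Br)=CC1=O
A3 | alternative 2 | 7-chloro-2-(4-chloro-2-nitrophenyl)-3,4-dimethoxy-9-(4-methylbenzenesulfonyl)-9H-carbazole | COc1c(OC)c(-c2ccc(Cl)cc2[N+](=O)[O-])cc2c1c1ccc(Cl)cc1n2S(=O)(=O)c1ccc(C)cc1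
A4 | alternative 2 | N-[5-chloro-2-(methoxyethynyl)phenyl]-N-ethynyl-4-methylbenzenesulfonamide | COC#Cc1ccc(Cl)cc1N(C#C)S(=O)(=O)c1ccc(C)cc1
A5 | alternative 2 | 4-chloro-1-(methoxyethynyl)-2-nitrobenzene | COC#Cc1ccc(Cl)cc1[N+](=O)[O-]
A6 | alternative 3 | tert-butyl 2,9-dichloro-5,6-dimethoxy-11H-indolo[2,3-a]carbazole-12-carboxylate | COc1c(OC)c2c3ccc(Cl)cc3[nH]c2c2c1c1ccc(Cl)cc1n2C(=O)OC(C)(C)C
A7 | alternative 3 | tert-butyl 2-[(2-azido-4-chlorophenyl)ethynyl]-6-chloro-3-(1,2-dimethoxyethenyl)-1H-indole-1-carboxylate (alkene geometry not defined) | COC=C(OC)c1c(C#Cc2ccc(Cl)cc2N=[N+]=[N-])n(C(=O)OC(C)(C)C)c2cc(Cl)ccc12
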